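**Retrosynthetic overview**
1. Target ⇒ break O1–C2 to reach the fully unprotected, open-chain (E)-2',4',6'-trihydroxy-3'-prenyl-4-prenyloxychalcone. In the forward direction this is a chalcone-isomerase-like 6-endo oxa-Michael closure as the last step. One chiral Lewis-acid catalyst must set C2 as (S) and choose O-2' over O-6' (8-prenyl rather than 6-prenyl).
2. Chalcone ⇒ break Cα=Cβ to 3-prenylphloroacetophenone and 4-prenyloxybenzaldehyde, joined without protecting groups through the polylithiated ketone.
3. 3-Prenylphloroacetophenone ⇒ phloroacetophenone + prenyl bromide (C-prenylation before ring closure, as on the hop chalcone pathway). The aldehyde ⇒ 4-hydroxybenzaldehyde + prenyl bromide.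
4. Ring order: rings A and B are bought as arenes. Ring C is the only ring formed, and it is formed last.

**Sense of induction:** whichever enantiomer of the pipecolic acid-derived ligand delivers the (2S) series is taken. The choice is settled by checking the product's CD on the first run ((2S)-flavanones show a positive band near 330 nm and a negative band near 290 nm).

**Ligand:** PiPr2 is the C2-symmetric propane-1,3-diyl-bridged bis[pipecolic acid 2,6-diisopropylanilide] N,N'-dioxide, a neutral tetradentate O4 donor.

**Step 1**
Reactants: 1 2',4',6'-trihydroxyacetophenone (phloroacetophenone); 2 prenyl bromide (1-bromo-3-methylbut-2-ene)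
Product: 3 1-[2,4,6-trihydroxy-3-(3-methylbut-2-en-1-yl)phenyl]ethan-1-one (3-prenylphloroacetophenone)
Conditions: KOH (1.1 equiv), 2 (0.95 equiv), H2O, 0 °C to rt, 3 h; then 1 M HCl
Reagents that add atoms: prenyl bromide (2), CC(C)=CCBr
Why: This is C-alkylation of an ambident phloroglucinol-type phenoxide (SN2 on the allylic bromide); in water the oxygens are hydrogen-bond solvated so the soft ring carbon reacts, C3 and C5 are equivalent so only one mono-C-prenyl product is possible, a slight deficit of bromide limits diprenylation, and no stereocentre is formed.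

**Step 2**
Reactants: 4 4-hydroxybenzaldehyde; 2 prenyl bromide
Product: 5 4-[(3-methylbut-2-en-1-yl)oxy]benzaldehyde
Conditions: K2CO3 (1.5 equiv), acetone, reflux, 6 h
Reagents that add atoms: prenyl bromide (2), CC(C)=CCBr
Why: This is a Williamson ether synthesis in which a simple phenoxide in a polar aprotic solvent alkylates on oxygen at the primary allylic carbon (SN2, no allylic transposition); the aldehyde tolerates carbonate and no stereocentre is formed.

**Step 3**
Reactants: 3 3-prenylphloroacetophenone; 5 4-prenyloxybenzaldehyde
Product: 7 (E)-2',4',6'-trihydroxy-3'-prenyl-4-prenyloxychalcone, via aldol adduct 6 (not isolated)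
Conditions: LiN(SiMe3)2 (4.2 equiv), THF, −78 to 0 °C, 1 h; then 5, −78 °C to rt, 16 h; inverse quench into 1 M HCl, 0 °C
Reagents that add atoms: none
Why: This is a Claisen–Schmidt crossed aldol condensation with E1cB loss of LiOH; four equivalents of amide base turn 3 into its soluble trilithium phenoxide lithium enolate, a known way to condense free polyhydroxyacetophenones without protection, no free amide is left to convert 5 into its N-silylimine, 5 cannot enolise, conjugation drives dehydration to the (E)-alkene so the carbinol centre of 6 disappears, and the ring-open polyanion persists until the fast cold acid quench.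

**Step 4**
Reactants: 7 (E)-2',4',6'-trihydroxy-3'-prenyl-4-prenyloxychalcone
Product: 8 (2S)-5,7-dihydroxy-8-prenyl-4'-prenyloxyflavanone (CNP0558191.1)
Conditions: Ni(acac)2 (10 mol%), PiPr2 (11 mol%, its enantiomer chosen for (2S)-8), 4 Å MS, anisole, 0 °C, 48 h; then 10% aq. citric acid
Reagents that add atoms: none
Why: Proposed new method: a chalcone-isomerase-like 6-endo-trig intramolecular oxa-Michael addition in which the substrate's own 6'-OH/C=O pair (a salicyloyl O,O-chelator) replaces the sacrificial ester that known Lewis-acid systems need for two-point binding; loss of Hacac gives an octahedral divalent-nickel chelate that should form at the unhindered 6'-oxygen, because the 2'-oxygen is flanked by the prenyl group and clashes with the 2,6-diisopropylanilide walls of the ligand, so the enone is activated while the only ortho oxygen left to attack is O-2', giving the 8-prenyl and not the 6-prenyl skeleton; the remaining small acac anion serves as general base, the ligand pocket admits only the twisted s-trans rotamer that presents the Si face of C-β to O-2', which sets C2 as (S), and proton transfer from fresh 7 releases 8 under near-neutral conditions that spare both prenyl groups and do not racemise the product; the closest known reaction types are the N,N'-dioxide/Ni(acac)2-catalysed asymmetric oxa-Michael cyclisation of ester-activated 2'-hydroxychalcones to flavanones and the cinchona-thiourea cyclisation of simple 2'-hydroxychalcones.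

**Compound list**
1 | 2',4',6'-trihydroxyacetophenone | CC(=O)c1c(O)cc(O)cc1O | starting material
2 | prenyl bromide (1-bromo-3-methylbut-2-ene) | CC(C)=CCBr | starting material
3 | 1-[2,4,6-trihydroxy-3-(3-methylbut-2-en-1-yl)phenyl]ethan-1-one | CC(=O)c1c(O)cc(O)c(CC=C(C)C)c1O | intermediate
4 | 4-hydroxybenzaldehyde | O=Cc1ccc(O)cc1 | starting material
5 | 4-[(3-methylbut-2-en-1-yl)oxy]benzaldehyde | CC(C)=CCOc1ccc(C=O)cc1 | intermediate
6 | racemic 3-hydroxy-1-[2,4,6-trihydroxy-3-prenylphenyl]-3-[4-(prenyloxy)phenyl]propan-1-one (aldol adduct, present as its lithium salt, not isolated) | CC(C)=CCOc1ccc(C(O)CC(=O)c2c(O)cc(O)c(CC=C(C)C)c2O)cc1 | intermediate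
7 | (E)-1-[2,4,6-trihydroxy-3-(3-methylbut-2-en-1-yl)phenyl]-3-{4-[(3-methylbut-2-en-1-yl)oxy]phenyl}prop-2-en-1-one | CC(C)=CCOc1ccc(/C=C/C(=O)c2c(O)cc(O)c(CC=C(C)C)c2O)cc1 | intermediate
8 | (2S)-5,7-dihydroxy-8-(3-methylbut-2-en-1-yl)-2-{4-[(3-methylbut-2-en-1-yl)oxy]phenyl}-2,3-dihydro-4H-chromen-4-one | CC(C)=CCOc1ccc([C@@H]2CC(=O)c3c(O)cc(O)c(CC=C(C)C)c3O2)cc1 | target

**Total step count:** 4.
**Longest linear sequence:** 3 (1 → 3 → 7 → 8).

**Steps most likely to fail**

**Step 4.**
- Risks: the uncatalysed bias of such chalcones leans toward the 6-prenyl isomer. The ee on a non-activated enone may be modest. The product can inhibit the catalyst through its own 5-OH/C=O chelate, and retro-Michael reaction can cause scrambling.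
- Fallback: it sets out from 7 and comes back at 8. It gives up catalyst control in favour of thermodynamic closure, separation and recycling through the achiral chalcone.
- Compound 7 is cyclised with NaOAc in refluxing EtOH. This gives a chromatographically separable mixture of the racemic 8-prenylflavanone F1 and the racemic 6-prenylflavanone F2.
- F1 is resolved by preparative chiral SFC on an amylose tris(3,5-dimethylphenylcarbamate) phase into 8 and the (2R)-enantiomer F3.
- F2 and F3 are both reopened with aqueous KOH to the chalcone polyanion. A cold acid quench returns them as 7 for another pass.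

**Step 3.**
- Risks: the enolate of a very electron-rich polyanion may be sluggish, the aldehyde may be diverted to its N-silylimine, and some ring closure may occur on work-up.
- Fallback: it sets out from 3 and comes back at 7, and it replaces the polyanion tactic with a protecting-group tactic.
- MeOCH2Cl (2.2 equiv) and iPr2NEt in CH2Cl2 at 0 °C give 2-hydroxy-4,6-bis(methoxymethoxy)-3-prenylacetophenone F4.
- A classical KOH/EtOH–H2O Claisen–Schmidt condensation with 5 gives (E)-2'-hydroxy-4',6'-bis(methoxymethoxy)-3'-prenyl-4-prenyloxychalcone F5.
- Brief HCl in MeOH at rt removes both acetals to give 7.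

**Step 1.**
- Risks: diprenylation, geminal dialkylation with dearomatisation, and O-alkylation.
- Fallback: it sets out from 1 and comes back at 3. It switches from phenoxide alkylation to an acid-mediated Friedel–Crafts prenylation.
- Treating 1 with 2-methylbut-3-en-2-ol and BF3·OEt2 in dioxane at rt generates the dimethylallyl cation. This cation attacks the neutral arene only at carbon, so O-alkylated and dearomatised products are avoided. No new isolable compound lies on the way.

**Further compounds**
F1 | step 4 | racemic 5,7-dihydroxy-8-prenyl-4'-prenyloxyflavanone | CC(C)=CCOc1ccc(C2CC(=O)c3c(O)cc(O)c(CC=C(C)C)c3O2)cc1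
F2 | step 4 | racemic 5,7-dihydroxy-6-prenyl-4'-prenyloxyflavanone | CC(C)=CCOc1ccc(C2CC(=O)c3c(O)c(CC=C(C)C)c(O)cc3O2)cc1
F3 | step 4 | (2R)-5,7-dihydroxy-8-prenyl-4'-prenyloxyflavanone | CC(C)=CCOc1ccc([C@H]2CC(=O)c3c(O)cc(O)c(CC=C(C)C)c3O2)cc1
F4 | step 3 | 1-[2-hydroxy-4,6-bis(methoxymethoxy)-3-(3-methylbut-2-en-1-yl)phenyl]ethan-1-one | CC(=O)c1c(OCOC)cc(OCOC)c(CC=C(C)C)c1O
F5 | step 3 | (E)-2'-hydroxy-4',6'-bis(methoxymethoxy)-3'-prenyl-4-prenyloxychalcone | CC(C)=CCOc1ccc(/C=C/C(=O)c2c(OCOC)cc(OCOC)c(CC=C(C)C)c2O)cc1
F0 | step 1 | none | none
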